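**Plan**
Cuts: C8–OH and C3'–OH are masked as methyl and benzyl ethers. Ring B (pyranone) is opened at O2–C3 and the side chain is detached at C4–C4a, which leaves 2-iodo-4,6-dimethoxybenzoic acid (ring A) and a 5'-allyl γ-lactone (ring C). Ring C is then cut at C5'–CHCl2 and O1'–C2' together.
Enabling feature: C2', C3', C4' and C5' of ring C are the four carbons of L-malic acid. With C5' as a ketone, the C3' oxygen lies β to it, so a six-membered magnesium chelate can form, and the C2' ester lies γ to it, so the new alkoxide closes a five-membered ring.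
Forward order: malic acid → allyl ketone → ring C with CHCl2 (key step) → ring A joined by a Heck reaction → ring B closed by oxidative lactonization → both ethers cleaved with BCl3.
Stereochemistry: C3' (S) comes from L-malic acid and none of its bonds is ever broken. C5' (R in the target) is induced from C3' by 1,3-anti addition to the chelated ketone, which places CHCl2 cis to the C3' oxygen on ring C.

Key step: step 6

Remark: primed locants belong to ring C (O1', C2' carbonyl, C3' carbinol, C4' methylene, C5' quaternary carbon). The CIP letter at C5' changes from S to R when ring B is formed, with no change in space.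

Step 1
Reactants: 1 L-malic acid
Product: 2 (S)-2-(2,2-dimethyl-5-oxo-1,3-dioxolan-4-yl)acetic acid
Conditions: 2,2-dimethoxypropane, TsOH·H2O (cat.), rt
Reagents that add atoms: 2,2-dimethoxypropane COC(C)(C)OC
Why: Acid-catalysed transketalization closes the five-membered dioxolanone over the α-hydroxy acid pair (C2'/C3') in preference to a six-membered ring over the β-carboxyl, so the carboxyl that becomes C5' stays free and the S carbinol carbon keeps all its bonds.

Step 2
Reactants: 2 (S)-2-(2,2-dimethyl-5-oxo-1,3-dioxolan-4-yl)acetic acid
Product: 3 (S)-2-(2,2-dimethyl-5-oxo-1,3-dioxolan-4-yl)acetyl chloride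
Conditions: (COCl)2, DMF (cat.), CH2Cl2, 0 °C → rt
Reagents that add atoms: oxalyl chloride O=C(Cl)C(=O)Cl
Why: Acid chloride formation through the chloroiminium species from catalytic DMF is a standard carboxyl activation that needs neither base nor heat, so the acetonide and the C3' centre are left alone.

Step 3
Reactants: 3 (S)-2-(2,2-dimethyl-5-oxo-1,3-dioxolan-4-yl)acetyl chloride; 4 allyltributylstannane
Product: 5 (S)-2,2-dimethyl-5-(2-oxopent-4-en-1-yl)-1,3-dioxolan-4-one
Conditions: Pd(PPh3)4 (3 mol %), THF, 50 °C
Reagents that add atoms: none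
Why: Stille acylation, in which zerovalent palladium inserts into the acyl carbon–chlorine bond, tin transfers the allyl group and reductive elimination gives the ketone under neutral conditions that spare the dioxolanone and should keep the alkene β,γ.

Step 4
Reactants: 5 (S)-2,2-dimethyl-5-(2-oxopent-4-en-1-yl)-1,3-dioxolan-4-one
Product: 6 methyl (S)-2-hydroxy-4-oxohept-6-enoate
Conditions: MeOH, CSA (cat.), rt
Reagents that add atoms: methanol CO
Why: Acid-catalysed transesterification of the activated dioxolanone carbonyl by methanol releases acetone and frees the C3' hydroxyl without base, which avoids alkene migration and β-elimination and leaves the S centre untouched.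

Step 5
Reactants: 6 methyl (S)-2-hydroxy-4-oxohept-6-enoate
Product: 7 methyl (S)-2-(benzyloxy)-4-oxohept-6-enoate
Conditions: BnOC(=NH)CCl3, TfOH (cat.), cyclohexane–CH2Cl2, 0 °C → rt
Reagents that add atoms: benzyl 2,2,2-trichloroacetimidate N=C(OCc1ccccc1)C(Cl)(Cl)Cl
Why: Trichloroacetimidate benzylation under catalytic TfOH is the established base-free O-alkylation for α-hydroxy esters and β-hydroxy carbonyl compounds, and since only the O–H bond reacts the S configuration is retained.

Step 6
Reactants: 7 methyl (S)-2-(benzyloxy)-4-oxohept-6-enoate; 8 dichloromethane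
Product: 11 (3S,5S)-5-allyl-3-(benzyloxy)-5-(dichloromethyl)oxolan-2-one, via dichloromethyllithium 9 (not isolated), via tertiary alkoxide 10 (not isolated)
Conditions: 8, n-BuLi, THF–Et2O, −100 °C; cold cannula into 7 precomplexed with MgBr2·OEt2 (1.2 equiv), CH2Cl2–Et2O, −100 °C, then → −40 °C; AcOH, −40 °C → rt
Reagents that add atoms: none
Why: MgBr2 binds the C5' ketone oxygen and the C3' benzyloxy oxygen of 7 in a six-membered chelate, and carbenoid 9 (or the less basic Cl2CHMgBr formed from it by lithium–magnesium exchange) adds 1,2 to the activated carbonyl to give alkoxide 10. The closest known reaction types are the addition of dichloromethyllithium to enolizable ketones and the chelation-controlled 1,3-anti addition of organometallics to β-alkoxy carbonyl compounds, and running both at once on an allyl ketone is an extrapolation from them. The new C5' centre is controlled by C3': C2' projects from one face of the chelate, the nucleophile enters from the other, and the resulting 1,3-anti relation of the two oxygens (chain read through CHCl2) becomes CHCl2 cis to OBn on ring C, which is 5S in 11; an extra magnesium contact to the ester carbonyl would pin C2' over the same face and act in the same sense. Ring C closes by 5-exo-trig attack of alkoxide 10 on the magnesium-activated α-alkoxy methyl ester with loss of methoxide, which should outrun 3-exo-tet displacement of chloride (chloro-epoxide formation) as long as the mixture stays at or below −40 °C. The step needs addition rather than deprotonation (at the CH2 between carbonyl and vinyl, or at C4' with loss of benzyl oxide) and attack on the ketone rather than the ester; the first is served by −100 °C, by Lewis-acid activation and by making 9 with n-BuLi so that no amine sits beside MgBr2, and the second by the higher electrophilicity of the chelated ketone and a near-stoichiometric charge of 9.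

Step 7
Reactants: 12 1-iodo-3,5-dimethoxybenzene
Product: 14 2-iodo-4,6-dimethoxybenzaldehyde, via aryl iminium salt 13 (not isolated)
Conditions: POCl3, DMF, 0 → 80 °C; then H2O, 0 °C → rt
Reagents that add atoms: N,N-dimethylformamide CN(C)C=O; water O
Why: Vilsmeier–Haack formylation of the activated arene goes para to one methoxy group and ortho to the other, next to iodine, which is the position known to react in 1-halo-3,5-dimethoxybenzenes, and water then hydrolyses iminium salt 13.

Step 8
Reactants: 14 2-iodo-4,6-dimethoxybenzaldehyde
Product: 15 2-iodo-4,6-dimethoxybenzoic acid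
Conditions: NaClO2, NaH2PO4, 2-methyl-2-butene, t-BuOH–H2O, rt
Reagents that add atoms: sodium chlorite [Na+].[O-]Cl=O
Why: Pinnick oxidation takes the aldehyde to the acid under buffered conditions in which the carbon–iodine bond is inert and 2-methyl-2-butene intercepts the hypochlorous acid that would otherwise chlorinate the electron-rich ring.

Step 9
Reactants: 11 (3S,5S)-5-allyl-3-(benzyloxy)-5-(dichloromethyl)oxolan-2-one; 15 2-iodo-4,6-dimethoxybenzoic acid
Product: 16 2-{(E)-3-[(2S,4S)-4-(benzyloxy)-2-(dichloromethyl)-5-oxooxolan-2-yl]prop-1-en-1-yl}-4,6-dimethoxybenzoic acid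
Conditions: Pd(OAc)2 (5 mol %), Bu4NCl, NaHCO3, DMF, 70 °C; acidic work-up
Reagents that add atoms: none
Why: Heck reaction under ligand-free phase-transfer conditions, in which the arylpalladium species delivers its aryl group to the unhindered terminal carbon and β-hydride elimination of a benzylic hydrogen gives the conjugated E alkene, while bicarbonate is too weak a base to epimerize C3' or to touch the lactone and the CHCl2 group.

Step 10
Reactants: 16 2-{(E)-3-[(2S,4S)-4-(benzyloxy)-2-(dichloromethyl)-5-oxooxolan-2-yl]prop-1-en-1-yl}-4,6-dimethoxybenzoic acid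
Product: 17 3-{[(2R,4S)-4-(benzyloxy)-2-(dichloromethyl)-5-oxooxolan-2-yl]methyl}-6,8-dimethoxy-1H-isochromen-1-one
Conditions: PdCl2(MeCN)2 (10 mol %), 1,4-benzoquinone, THF, 50 °C
Reagents that add atoms: none
Why: Wacker-type intramolecular oxypalladation of a 2-alkenylbenzoic acid, in which the carboxylate attacks the alkene carbon remote from ring A (6-endo-trig) because palladium then rests on benzylic C4, β-hydride elimination of C3–H gives the isocoumarin, and benzoquinone returns zerovalent palladium to the divalent state.

Step 11
Reactants: 17 3-{[(2R,4S)-4-(benzyloxy)-2-(dichloromethyl)-5-oxooxolan-2-yl]methyl}-6,8-dimethoxy-1H-isochromen-1-one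
Product: 18 3-{[(2R,4S)-2-(dichloromethyl)-4-hydroxy-5-oxooxolan-2-yl]methyl}-8-hydroxy-6-methoxy-1H-isochromen-1-one (CNP0072605.2)
Conditions: BCl3, pentamethylbenzene, CH2Cl2, −78 °C → rt; then H2O
Reagents that add atoms: none
Why: BCl3 ether cleavage, in which the benzyl ether is ionized at low temperature with pentamethylbenzene as a non-basic trap for the benzyl cation, and on warming boron chelated between the C1 carbonyl and the peri C8 oxygen removes only that methyl group, so the C6 methyl ether, both lactones, CHCl2 and both stereocentres remain.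

**Compound list**
1 | L-malic acid | O=C(O)C[C@H](O)C(=O)O | starting material
2 | (S)-2-(2,2-dimethyl-5-oxo-1,3-dioxolan-4-yl)acetic acid | O=C(O)C[C@@H]1OC(C)(C)OC1=O | intermediate
3 | (S)-2-(2,2-dimethyl-5-oxo-1,3-dioxolan-4-yl)acetyl chloride | O=C(Cl)C[C@@H]1OC(C)(C)OC1=O | intermediate
4 | allyltributylstannane | C=CC[Sn](CCCC)(CCCC)CCCC | starting material
5 | (S)-2,2-dimethyl-5-(2-oxopent-4-en-1-yl)-1,3-dioxolan-4-one | C=CCC(=O)C[C@@H]1OC(C)(C)OC1=O | intermediate
6 | methyl (S)-2-hydroxy-4-oxohept-6-enoate | C=CCC(=O)C[C@H](O)C(=O)OC | intermediate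
7 | methyl (S)-2-(benzyloxy)-4-oxohept-6-enoate | C=CCC(=O)C[C@H](OCc1ccccc1)C(=O)OC | intermediate
8 | dichloromethane | ClCCl | starting material
9 | dichloromethyllithium | [Li]C(Cl)Cl | intermediate
10 | alkoxide of methyl (2S,4S)-2-(benzyloxy)-4-(dichloromethyl)-4-hydroxyhept-6-enoate, magnesium-chelated in the flask and drawn as the lithium salt | C=CC[C@@]([O-])(C(Cl)Cl)C[C@H](OCc1ccccc1)C(=O)OC.[Li+] | intermediate
11 | (3S,5S)-5-allyl-3-(benzyloxy)-5-(dichloromethyl)oxolan-2-one | C=CC[C@@]1(C(Cl)Cl)C[C@H](OCc2ccccc2)C(=O)O1 | intermediate
12 | 1-iodo-3,5-dimethoxybenzene | COc1cc(I)cc(OC)c1 | starting material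
13 | N-(2-iodo-4,6-dimethoxybenzylidene)-N-methylmethanaminium dichlorophosphate | COc1cc(I)c(C=[N+](C)C)c(OC)c1.[O-]P(=O)(Cl)Cl | intermediate
14 | 2-iodo-4,6-dimethoxybenzaldehyde | COc1cc(I)c(C=O)c(OC)c1 | intermediate
15 | 2-iodo-4,6-dimethoxybenzoic acid | COc1cc(I)c(C(=O)O)c(OC)c1 | intermediate
16 | 2-{(E)-3-[(2S,4S)-4-(benzyloxy)-2-(dichloromethyl)-5-oxooxolan-2-yl]prop-1-en-1-yl}-4,6-dimethoxybenzoic acid | COc1cc(OC)c(C(=O)O)c(/C=C/C[C@@]2(C(Cl)Cl)C[C@H](OCc3ccccc3)C(=O)O2)c1 | intermediate
17 | 3-{[(2R,4S)-4-(benzyloxy)-2-(dichloromethyl)-5-oxooxolan-2-yl]methyl}-6,8-dimethoxy-1H-isochromen-1-one | COc1cc(OC)c2c(=O)oc(C[C@@]3(C(Cl)Cl)C[C@H](OCc4ccccc4)C(=O)O3)cc2c1 | intermediate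
18 | 3-{[(2R,4S)-2-(dichloromethyl)-4-hydroxy-5-oxooxolan-2-yl]methyl}-8-hydroxy-6-methoxy-1H-isochromen-1-one | COc1cc(O)c2c(=O)oc(C[C@@]3(C(Cl)Cl)C[C@H](O)C(=O)O3)cc2c1 | target

**Count**
Total steps: 11. Longest linear sequence: 9 (steps 1–6 and 9–11).

**Steps most likely to fail**

1. Step 6.
   - What may go wrong: the carbenoid may deprotonate instead of adding, which moves the alkene into conjugation or expels benzyl oxide from C3'. The ethereal solvent that carries it may loosen the chelate, so that both faces of the ketone are attacked alike. Slow ring closure would leave time for chloride displacement.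
   - Fallback: it sets out from 7 and comes back at 11, changes the nucleophile and gives up induction.
     - Me3SiCCl3 with catalytic Bu4NOAc in THF at −20 °C transfers the much less basic trichloromethyl anion to the ketone. This should give methyl (2S)-2-(benzyloxy)-4-(trichloromethyl)-4-(trimethylsilyloxy)hept-6-enoate F1 as both C4 epimers.
     - TsOH·H2O in warm toluene removes the silyl group and lactonizes, and the two lactones are separated by chromatography.
     - The epimer with CCl3 cis to OBn, (3S,5S)-5-allyl-3-(benzyloxy)-5-(trichloromethyl)oxolan-2-one F2, is treated with one equivalent of Bu3SnH (Et3B, air, toluene, 0 °C). This radical-chain hydrodechlorination should stop at CHCl2, because each further chlorine is abstracted more slowly, and so delivers 11.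

2. Step 9.
   - What may go wrong: after insertion, β-hydride elimination may also run toward the C5' side and give the non-conjugated alkene, an allylic carboxylate that zerovalent palladium can ionize. Branched insertion is a further drain, as is loss of CO2 from the electron-rich, doubly ortho-substituted acid at divalent palladium.
   - Fallback: it sets out from 11 (with 15 as partner) and comes back at 16, and fixes alkene position and geometry before the aryl–carbon bond is made.
     - Cross-metathesis of 11 with vinylboronic acid pinacol ester (second-generation Grubbs catalyst, CH2Cl2, reflux) should give (3S,5S)-3-(benzyloxy)-5-(dichloromethyl)-5-[(E)-3-(4,4,5,5-tetramethyl-1,3,2-dioxaborolan-2-yl)allyl]oxolan-2-one F3.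
     - Suzuki–Miyaura coupling of F3 with 15 (PdCl2(dppf), CsF, dioxane, 60 °C) then gives 16 without any palladium hydride step.

3. Step 5.
   - What may go wrong: under TfOH the alkene of 6 may migrate into conjugation. The β-hydroxy ketone may also lose water to the 4-oxo-2-enoate before the poorly nucleophilic α-hydroxy ester oxygen is benzylated.
   - Fallback: it sets out from 1 and comes back at 7, puts ester and benzyl ether in place first and makes the allyl ketone last, so that this ketone never meets acid.
     - Trifluoroacetic anhydride converts 1 into (S)-2-(trifluoroacetoxy)succinic anhydride F4.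
     - Methanol opens F4 at the carbonyl next to the acyloxy group and strips the trifluoroacetate, giving (S)-3-hydroxy-4-methoxy-4-oxobutanoic acid F5.
     - Excess benzyl trichloroacetimidate with catalytic TfOH benzylates both the hydroxyl and the carboxyl, giving 4-benzyl 1-methyl (S)-2-(benzyloxy)butanedioate F6.
     - Hydrogenolysis over Pd/C in MeOH with added pyridine, which suppresses benzyl ether cleavage, frees only the acid, (S)-3-(benzyloxy)-4-methoxy-4-oxobutanoic acid F7.
     - Oxalyl chloride with catalytic DMF gives methyl (S)-2-(benzyloxy)-4-chloro-4-oxobutanoate F8, and Stille acylation with 4 under the conditions of step 3 gives 7.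

**Further compounds**
F1 | step 6 | methyl (2S)-2-(benzyloxy)-4-(trichloromethyl)-4-(trimethylsilyloxy)hept-6-enoate, both C4 epimers | C=CCC(O[Si](C)(C)C)(C(Cl)(Cl)Cl)C[C@H](OCc1ccccc1)C(=O)OC
F2 | step 6 | (3S,5S)-5-allyl-3-(benzyloxy)-5-(trichloromethyl)oxolan-2-one | C=CC[C@@]1(C(Cl)(Cl)Cl)C[C@H](OCc2ccccc2)C(=O)O1
F3 | step 9 | (3S,5S)-3-(benzyloxy)-5-(dichloromethyl)-5-[(E)-3-(4,4,5,5-tetramethyl-1,3,2-dioxaborolan-2-yl)allyl]oxolan-2-one | CC1(C)OB(/C=C/C[C@@]2(C(Cl)Cl)C[C@H](OCc3ccccc3)C(=O)O2)OC1(C)C
F4 | step 5 | (S)-2-(trifluoroacetoxy)succinic anhydride | O=C1C[C@H](OC(=O)C(F)(F)F)C(=O)O1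
F5 | step 5 | (S)-3-hydroxy-4-methoxy-4-oxobutanoic acid | O=C(O)C[C@H](O)C(=O)OC
F6 | step 5 | 4-benzyl 1-methyl (S)-2-(benzyloxy)butanedioate | O=C(C[C@H](OCc1ccccc1)C(=O)OC)OCc1ccccc1
F7 | step 5 | (S)-3-(benzyloxy)-4-methoxy-4-oxobutanoic acid | O=C(O)C[C@H](OCc1ccccc1)C(=O)OC
F8 | step 5 | methyl (S)-2-(benzyloxy)-4-chloro-4-oxobutanoate | O=C(Cl)C[C@H](OCc1ccccc1)C(=O)OC
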